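The flavone is disconnected at both bonds to the C4 carbonyl carbon, which sits between C4a of ring A and the C3–C2 unit bearing ring B. Ring A is a phloroglucinol. In its tris(methoxymethyl) ether the oxygens O5, O7 and O1 are equivalent by threefold symmetry, so 2-iodo-1,3,5-tris(methoxymethoxy)benzene is a single compound and ring closure raises no regiochemical question. One palladium-catalysed carbonylative alkynylation unites this iodide, carbon monoxide and benzyl-protected 4-ethynylphenol, making C4a–C4 and C4–C3 at once as an open-chain ynone. Acid then unmasks the phenols and closes ring C, the chelated 5-OH leaves only O7 open to sulfation, and hydrogenolysis frees O4'.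

Key step: step 3

Remark on the chemistry: aryl sulfate monoesters are handled as their sodium salts (counter-ion exchange at work-up) and are drawn in the neutral hydrogen sulfate form of the target; the free acid is released only at the end by brief cold contact with a strong-acid ion-exchange resin.

Step 1
Reactants: 1 phloroglucinol
Product: 2 1,3,5-tris(methoxymethoxy)benzene
Conditions: NaH (3.5 equiv), MOMCl (3.5 equiv), DMF, 0 °C to rt
Reagents that add atoms: chloromethyl methyl ether (MOMCl), COCCl
Why: Threefold Williamson-type O-alkylation of the sodium phenoxides by the hard, oxocarbenium-like electrophile MOMCl in DMF should favour O- over C-alkylation and give the symmetric tris-acetal.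

Step 2
Reactants: 2 1,3,5-tris(methoxymethoxy)benzene
Product: 4 2-iodo-1,3,5-tris(methoxymethoxy)benzene, via aryllithium 3 (not isolated)
Conditions: n-BuLi (1.1 equiv), THF, 0 °C; then I2, THF, −78 °C to rt
Reagents that add atoms: iodine, II
Why: Directed ortho-metalation should occur cleanly because every ring C–H lies between two lithium-coordinating methoxymethoxy groups and all three positions are equivalent, and electrophilic trapping of the aryllithium with iodine then gives the mono-iodide.

Step 3
Reactants: 4 2-iodo-1,3,5-tris(methoxymethoxy)benzene; 5 1-(benzyloxy)-4-ethynylbenzene; 6 carbon monoxide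
Product: 7 3-[4-(benzyloxy)phenyl]-1-[2,4,6-tris(methoxymethoxy)phenyl]prop-2-yn-1-one
Conditions: PdCl2(PPh3)2 (5 mol%), CuI (2 mol%), Et3N (3 equiv), THF, CO (5 bar), 40 °C, degassed
Reagents that add atoms: none
Why: PdCl2(PPh3)2 is reduced in the flask to zerovalent palladium, which inserts into the C–I bond of 4; CO then binds and the electron-rich aryl group migrates onto it, giving an aroyl-palladium species in which the former iodinated carbon (future C4a) carries C4. The copper acetylide formed from 5, copper iodide (CuI) and Et3N hands its alkynyl group to this acyl complex, and reductive elimination forms C4–C3 and regenerates zerovalent palladium. The closest known reaction type is the carbonylative Sonogashira coupling of aryl iodides with terminal alkynes under CO, applied here to a doubly ortho-substituted, electron-rich iodide. No ring is closed and no stereocenter is created, so the selectivity needed is carbonylative over direct alkynylation, together with suppression of oxidative alkyne dimerisation. The two ortho methoxymethoxy groups of 4 shield the aryl-palladium from the bulky acetylide while the small CO ligand still reaches the metal, and CO pressure and exclusion of air reinforce this bias. Because 4 is threefold-symmetric, a single ynone should result and either flanking oxygen can later become O1.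

Step 4
Reactants: 7 3-[4-(benzyloxy)phenyl]-1-[2,4,6-tris(methoxymethoxy)phenyl]prop-2-yn-1-one
Product: 9 2-[4-(benzyloxy)phenyl]-5,7-dihydroxy-4H-chromen-4-one (4'-O-benzylapigenin), via trihydroxy ynone 8 (not isolated)
Conditions: 3 M aq HCl, MeOH–THF, 60 °C
Reagents that add atoms: none
Why: Acid-catalysed acetal cleavage should free the three phenols, after which one of the two equivalent ortho hydroxyls adds to the alkyne carbon bearing ring B of the protonated ynone in an oxa-Michael 6-endo-dig cyclisation (directly or through a solvent adduct that loses methanol), a known acid-mediated flavone synthesis from ortho-hydroxyaryl ynones that the aryl benzyl ether should tolerate.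

Step 5
Reactants: 9 2-[4-(benzyloxy)phenyl]-5,7-dihydroxy-4H-chromen-4-one
Product: 10 2-[4-(benzyloxy)phenyl]-5-hydroxy-4-oxo-4H-chromen-7-yl hydrogen sulfate
Conditions: SO3·pyridine (1.5 equiv), pyridine, 25 °C
Reagents that add atoms: sulfur trioxide–pyridine complex, O=S(=O)([O-])[n+]1ccccc1
Why: O-Sulfonation of a phenol by SO3·pyridine, a standard flavonoid sulfation, should occur at the acidic, unhindered 7-OH because the 5-OH is held in a hydrogen bond to the C4 carbonyl and O4' is blocked as its benzyl ether.

Step 6
Reactants: 10 2-[4-(benzyloxy)phenyl]-5-hydroxy-4-oxo-4H-chromen-7-yl hydrogen sulfate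
Product: 11 apigenin 7-sulfate (5-hydroxy-2-(4-hydroxyphenyl)-4-oxo-4H-chromen-7-yl hydrogen sulfate)
Conditions: H2 (1 atm), Pd/C (10 wt%), MeOH–THF, rt
Reagents that add atoms: none
Why: Catalytic hydrogenolysis of the aryl benzyl ether on Pd/C, run on the pyridine-free sodium salt because amines retard this reaction, should release O4' while the aryl sulfate and the conjugated C2–C3 double bond of the chromone survive one atmosphere of hydrogen at room temperature.

Compound list
1 | phloroglucinol | Oc1cc(O)cc(O)c1 | starting material
2 | 1,3,5-tris(methoxymethoxy)benzene | COCOc1cc(OCOC)cc(OCOC)c1 | intermediate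
3 | 2,4,6-tris(methoxymethoxy)phenyllithium | [Li]c1c(OCOC)cc(OCOC)cc1OCOC | intermediate
4 | 2-iodo-1,3,5-tris(methoxymethoxy)benzene | COCOc1cc(OCOC)c(I)c(OCOC)c1 | intermediate
5 | 1-(benzyloxy)-4-ethynylbenzene | C#Cc1ccc(OCc2ccccc2)cc1 | starting material
6 | carbon monoxide | [C-]#[O+] | starting material
7 | 3-[4-(benzyloxy)phenyl]-1-[2,4,6-tris(methoxymethoxy)phenyl]prop-2-yn-1-one | O=C(C#Cc1ccc(OCc2ccccc2)cc1)c1c(OCOC)cc(OCOC)cc1OCOC | intermediate
8 | 3-[4-(benzyloxy)phenyl]-1-(2,4,6-trihydroxyphenyl)prop-2-yn-1-one | O=C(C#Cc1ccc(OCc2ccccc2)cc1)c1c(O)cc(O)cc1O | intermediate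
9 | 2-[4-(benzyloxy)phenyl]-5,7-dihydroxy-4H-chromen-4-one (4'-O-benzylapigenin) | O=c1cc(-c2ccc(OCc3ccccc3)cc2)oc2cc(O)cc(O)c12 | intermediate
10 | 2-[4-(benzyloxy)phenyl]-5-hydroxy-4-oxo-4H-chromen-7-yl hydrogen sulfate | O=c1cc(-c2ccc(OCc3ccccc3)cc2)oc2cc(OS(=O)(=O)O)cc(O)c12 | intermediate
11 | apigenin 7-sulfate | O=c1cc(-c2ccc(O)cc2)oc2cc(OS(=O)(=O)O)cc(O)c12 | target

Total step count: 6. Longest linear sequence: 6 steps (1 to 11); compounds 5 and 6 are purchased and enter at step 3.

Steps most likely to fail

Step 3. Direct, non-carbonylative alkynylation, sluggish oxidative addition at the hindered electron-rich C–I bond, or oxidative dimerisation of the alkyne could erode the ynone. The fallback brings C4 in as a formyl carbon and uses only polar organometallic chemistry. It sets out from compound 2 and returns at compound 7.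
- Compound 2 is lithiated as in step 2 (through aryllithium 3) and quenched with DMF to give 2,4,6-tris(methoxymethoxy)benzaldehyde F1.
- Alkyne 5 is deprotonated with n-BuLi in THF at −78 °C to lithium [4-(benzyloxy)phenyl]acetylide F2.
- F2 adds to F1 to give, after NH4Cl quench, the racemic propargylic alcohol F3.
- Oxidation of F3 with MnO2 in CH2Cl2 should give ynone 7.

Step 5. Sulfation could spill over to the chelated 5-OH or stall, leaving ionic mixtures that are hard to separate. The fallback installs the sulfate as a neutral, chromatographable diester. It sets out from compound 9 and returns at compound 10.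
- Compound 9 is treated with 2,2,2-trichloroethyl chlorosulfate, Et3N and DMAP in THF at 0 °C to give the 7-O-(2,2,2-trichloroethyl) sulfate diester F4, which is purified on silica.
- Reductive fragmentation of the trichloroethyl group with Zn and HCO2NH4 in MeOH should unmask the monoester 10.

Step 4. Ring closure could take the 5-exo course to the aurone skeleton, or the benzyl ether could be lost on prolonged heating in acid. The fallback fixes the site of ring closure before the phenols are freed. It sets out from compound 7 and returns at compound 9.
- Et2NH in EtOH at rt adds to the ynone to give the (E)-enaminone F5.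
- Aqueous HCl in MeOH at 60 °C removes the acetals, and a freed ortho hydroxyl displaces diethylamine at C2 by addition–elimination, which can only form the six-membered ring, giving 9.

Further compounds
F1 | step 3 | 2,4,6-tris(methoxymethoxy)benzaldehyde | O=Cc1c(OCOC)cc(OCOC)cc1OCOC
F2 | step 3 | lithium [4-(benzyloxy)phenyl]acetylide | [Li]C#Cc1ccc(OCc2ccccc2)cc1
F3 | step 3 | racemic 3-[4-(benzyloxy)phenyl]-1-[2,4,6-tris(methoxymethoxy)phenyl]prop-2-yn-1-ol | OC(C#Cc1ccc(OCc2ccccc2)cc1)c1c(OCOC)cc(OCOC)cc1OCOC
F4 | step 5 | 2-[4-(benzyloxy)phenyl]-5-hydroxy-4-oxo-4H-chromen-7-yl 2,2,2-trichloroethyl sulfate | O=c1cc(-c2ccc(OCc3ccccc3)cc2)oc2cc(OS(=O)(=O)OCC(Cl)(Cl)Cl)cc(O)c12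
F5 | step 4 | (E)-3-[4-(benzyloxy)phenyl]-3-(diethylamino)-1-[2,4,6-tris(methoxymethoxy)phenyl]prop-2-en-1-one | CCN(CC)/C(=C/C(=O)c1c(OCOC)cc(OCOC)cc1OCOC)c1ccc(OCc2ccccc2)cc1
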